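**Plan** (azulene locants of the target: C1 = isopropyl carbinol, C3 = acetoxy carbon, C3a = quaternary methyl carbon, C4 = CH2, C5 = ketone, C6 = methyl-bearing carbon, C8 = aroyloxy carbon, C8a = ring-fusion CH)
- Retrosynthesis: the two esters come off last; C6=C7 comes from the saturated C5 ketone and the C6 methyl from enolate methylation; C8–O and C8a–H come from hydroboration of a C8=C8a alkene; the seven-membered ring is then cut at C3a–C4.
- Enabling feature: the C5 ketone is γ,δ to C8a=C8 through the quaternary C3a (C5(=O)–C4–C3a–C8a=C8), and C8 is an oxygen-bearing carbon. The C8 oxygen can therefore be lent to C5 in a temporary 2-methylideneoxolane ring (an allyl vinyl ether), made from a pent-4-yn-1-ol and consumed by a ring-expanding Claisen shift.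
- Forward ring order: six-membered ring of (S)-terpinen-4-ol → allylic hydroxylation, ozonolysis and aldol ring contraction to the five-membered ring carrying C1, C3 and the C8 aldehyde → butynyl chain at C8 → temporary oxolane → seven-membered ring.
- Stereochemistry: C1 from terpinen-4-ol; C3 by SeO2 hydroxylation cis to the tertiary hydroxyl; the C8 carbinol by CBS reduction, relayed to C3a in the Claisen shift; C8a and C8 by syn hydroboration anti to the isopropyl and angular methyl groups.

Key step: step 8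

Remark: (S)-terpinen-4-ol is assumed to be used as a single enantiomer; scalemic commercial lots would be enriched beforehand.

**Step 1**
Reactants: 1 (S)-terpinen-4-ol [(4S)-p-menth-1-en-4-ol]
Product: 2 (1R,3R)-4-methyl-1-(propan-2-yl)cyclohex-4-ene-1,3-diol (cis-diol)
Conditions: SeO2 (0.3 equiv), t-BuOOH, CH2Cl2, rt
Reagents that add atoms: selenium dioxide O=[Se]=O; tert-butyl hydroperoxide CC(C)(C)OO
Why: Riley-type SeO2 allylic hydroxylation (ene reaction at the more substituted alkene carbon, then [2,3] shift) should oxidise the ring CH2 next to the methyl-bearing carbon; removal of the pseudoaxial hydrogen on the face of the axial tertiary hydroxyl (isopropyl equatorial) places the new hydroxyl cis to it.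

**Step 2**
Reactants: 2 cis-diol
Product: 3 (1R,3R)-4-methyl-1-(propan-2-yl)-1,3-bis(triethylsilyloxy)cyclohex-4-ene
Conditions: TESOTf (2.5 equiv), 2,6-lutidine, CH2Cl2, −78 to 0 °C
Reagents that add atoms: triethylsilyl trifluoromethanesulfonate CC[Si](CC)(CC)OS(=O)(=O)C(F)(F)F
Why: Silyl triflate silylation should cap both the secondary and the hindered tertiary hydroxyl without touching a stereocentre.

**Step 3**
Reactants: 3 bis-silyl ether
Product: 5 (3S,5R)-6-oxo-3-(propan-2-yl)-3,5-bis(triethylsilyloxy)heptanal, via secondary ozonide 4 (not isolated)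
Conditions: O3, CH2Cl2, −78 °C; PPh3, −78 °C to rt
Reagents that add atoms: ozone [O-][O+]=O
Why: Ozonolysis with reductive work-up should cleave the only alkene to the methyl ketone and the aldehyde; both stereocentres are spectators.

**Step 4**
Reactants: 5 keto aldehyde
Product: 6 (3R,5R)-2-methyl-5-(propan-2-yl)-3,5-bis(triethylsilyloxy)cyclopent-1-ene-1-carbaldehyde
Conditions: piperidine (0.3 equiv), AcOH (0.3 equiv), toluene, 50 °C
Reagents that add atoms: none
Why: Amine-catalysed intramolecular aldol condensation (aldehyde enamine attacks the methyl ketone, five-membered ring) followed by acid-assisted loss of the new, free tertiary hydroxyl should give the tetrasubstituted enal, as in the ring contraction of limonene-type keto aldehydes; the β-silyloxy group is the poorer leaving group and no stereocentre is formed.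

**Step 5**
Reactants: 6 cyclopentene carbaldehyde; 7 (4-bromobut-1-yn-1-yl)trimethylsilane
Product: 10 1-[(3R,5R)-2-methyl-5-(propan-2-yl)-3,5-bis(triethylsilyloxy)cyclopent-1-en-1-yl]pent-4-yn-1-ol (both carbinol epimers), via Grignard reagent 8 (not isolated), via bromomagnesium alkoxide 9 (not isolated)
Conditions: 7, Mg, THF, rt; add 6, −78 to 0 °C; then MeOH, K2CO3, rt
Reagents that add atoms: none
Why: Grignard 1,2-addition to the enal (the fully substituted β-carbon excludes conjugate addition) followed by methanolysis of the C(sp)–Si bond should give the terminal alkynol; the carbinol centre is formed without control and is erased in step 6.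

**Step 6**
Reactants: 10 alkynol epimers
Product: 11 1-[(3R,5R)-2-methyl-5-(propan-2-yl)-3,5-bis(triethylsilyloxy)cyclopent-1-en-1-yl]pent-4-yn-1-one
Conditions: Dess–Martin periodinane, NaHCO3, CH2Cl2, 0 °C to rt
Reagents that add atoms: none
Why: Dess–Martin oxidation of the allylic secondary alcohol should give the enone under buffered conditions that spare the silyl ethers and the alkyne.

**Step 7**
Reactants: 11 enone
Product: 12 (1R)-1-[(3R,5R)-2-methyl-5-(propan-2-yl)-3,5-bis(triethylsilyloxy)cyclopent-1-en-1-yl]pent-4-yn-1-ol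
Conditions: (S)-2-methyl-CBS-oxazaborolidine (0.2 equiv), catecholborane, toluene, −78 °C; aq. NaOH work-up
Reagents that add atoms: none
Why: In the CBS reduction the ketone should bind anti to the larger cyclopentenyl group and receive hydride on one face, giving the (R)-carbinol (same sense as acetophenone to (R)-1-phenylethanol with the (S)-catalyst); catecholborane at −78 °C leaves the terminal alkyne untouched.

**Step 8**
Reactants: 12 (R)-alkynol
Product: 14 (1R,3R,3aS)-3a-methyl-1-(propan-2-yl)-1,3-bis(triethylsilyloxy)-2,3,3a,4,6,7-hexahydroazulen-5(1H)-one, via methylideneoxolane 13 (not isolated)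
Conditions: MeLi (0.1 equiv), phenetole, 185 °C, sealed tube
Reagents that add atoms: none
Why: The catalytic lithium alkoxide of 12 should add 5-exo-dig to the terminal alkyne and, after proton transfer, give the 2-methylideneoxolane 13, whose allyl vinyl ether unit (C4=C5–O–C8–C8a=C3a) undergoes a [3,3]-sigmatropic Claisen shift that forms C3a–C4, breaks C8–O, unveils the C5 ketone and moves the alkene to C8=C8a. The closest known reaction type is the base-catalysed tandem 5-exo-dig cyclisation–Claisen rearrangement of 1-alkenylpent-4-yn-1-ols, that is, the ring-expanding Claisen rearrangement of 2-methylene-5-vinyltetrahydrofurans to cyclohept-4-enones. The oxolane closes by anionic 5-exo-dig attack, and the seven-membered carbocycle closes by the sigmatropic ring expansion through a transition state imposed by the two-carbon bridge of the oxolane, which also makes the new ring alkene cis. The quaternary centre C3a is set by suprafacial 1,3-chirality transfer from the C8 carbinol: with the (R)-carbinol the departing oxygen and the arriving C4 lie on the face of the cyclopentene that carries the two silyloxy groups, so C4 ends cis to the C3 oxygen. The step needs the exocyclic rather than the endocyclic enol ether and a concerted [3,3] rather than an ionic [1,3] collapse; the acid-free aprotic medium and the constrained bicyclic transition state should secure both, and any silyl shift from O1 to the C8 alkoxide is a non-productive equilibrium because only the free C8 alkoxide can cyclise.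

**Step 9**
Reactants: 14 bicyclic ketone
Product: 16 (1R,3R,3aS)-3a,6-dimethyl-1-(propan-2-yl)-1,3-bis(triethylsilyloxy)-2,3,3a,4,6,7-hexahydroazulen-5(1H)-one (C6 epimers), via lithium enolate 15 (not isolated)
Conditions: LiN(iPr)2 (LDA), THF, −78 °C; MeI, −78 to −20 °C
Reagents that add atoms: iodomethane CI
Why: Kinetic enolate alkylation: deprotonation should occur at C6 rather than at the neopentyl C4 methylene beside the quaternary C3a, and C-methylation follows; the new C6 centre is formed as a mixture and becomes sp2 in step 15.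

**Step 10**
Reactants: 16 methyl ketone
Product: 17 (1R,3R,3aS)-3a,6-dimethyl-1-(propan-2-yl)-1,3-bis(triethylsilyloxy)-2,3,3a,4,6,7-hexahydro-1H-spiro[azulene-5,2'-[1,3]dioxolane] (C6 epimers)
Conditions: TMSOCH2CH2OTMS, TMSOTf (0.1 equiv), CH2Cl2, −78 to −20 °C; pyridine quench
Reagents that add atoms: 1,2-bis(trimethylsilyloxy)ethane C[Si](C)(C)OCCO[Si](C)(C)C
Why: TMSOTf-catalysed silyl-transfer ketalisation, driven by hexamethyldisiloxane formation, should mask the ketone against borane at low temperature without touching the silyl ethers or the alkene.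

**Step 11**
Reactants: 17 ketal alkene
Product: 19 (1R,3R,3aS,8R,8aR)-3a,6-dimethyl-1-(propan-2-yl)-1,3-bis(triethylsilyloxy)octahydro-1H-spiro[azulene-5,2'-[1,3]dioxolan]-8-ol (C6 epimers), via alkylborane 18 (not isolated)
Conditions: BH3·THF, THF, 0 °C to rt; NaOH, H2O2, 0 °C to rt
Reagents that add atoms: hydrogen peroxide OO
Why: Hydroboration–oxidation should place boron on the less substituted C8 and hydrogen on C8a in a syn addition from the face opposite the C1 isopropyl and C3a methyl groups that flank the alkene, giving the trans ring fusion and, after oxidation with retention, the C8 hydroxyl on the face of 8a-H.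

**Step 12**
Reactants: 19 alcohol; 20 4-[(tert-butyldimethylsilyl)oxy]benzoic acid
Product: 21 (1R,3R,3aS,8R,8aR)-3a,6-dimethyl-1-(propan-2-yl)-1,3-bis(triethylsilyloxy)octahydro-1H-spiro[azulene-5,2'-[1,3]dioxolan]-8-yl 4-[(tert-butyldimethylsilyl)oxy]benzoate (C6 epimers)
Conditions: DCC, DMAP (0.5 equiv), CH2Cl2, rt
Reagents that add atoms: none
Why: Steglich esterification should acylate the only free hydroxyl with retention at C8, as in the known acylation of the corresponding secondary hydroxyl of daucane diols.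

**Step 13**
Reactants: 21 ester
Product: 22 (1R,3R,3aS,8R,8aR)-1,3-dihydroxy-3a,6-dimethyl-5-oxo-1-(propan-2-yl)decahydroazulen-8-yl 4-[(tert-butyldimethylsilyl)oxy]benzoate (C6 epimers)
Conditions: 1 M HCl, THF, rt
Reagents that add atoms: water O
Why: Aqueous acid hydrolysis should remove the dioxolane and both triethylsilyl ethers, while the acid-tolerant aryl silyl ether, the ester and the tertiary alcohol persist at room temperature.

**Step 14**
Reactants: 22 diol ketone
Product: 23 (1R,3R,3aS,8R,8aR)-3-(acetyloxy)-1-hydroxy-3a,6-dimethyl-5-oxo-1-(propan-2-yl)decahydroazulen-8-yl 4-[(tert-butyldimethylsilyl)oxy]benzoate (C6 epimers)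
Conditions: Ac2O, pyridine, DMAP (cat.), CH2Cl2, 0 °C to rt
Reagents that add atoms: acetic anhydride CC(=O)OC(C)=O
Why: DMAP-catalysed acetylation should esterify the secondary C3 hydroxyl and leave the hindered tertiary C1 hydroxyl free.

**Step 15**
Reactants: 23 acetate
Product: 24 (1R,3R,3aS,8R,8aR)-3-(acetyloxy)-1-hydroxy-3a,6-dimethyl-5-oxo-1-(propan-2-yl)-1,2,3,3a,4,5,8,8a-octahydroazulen-8-yl 4-[(tert-butyldimethylsilyl)oxy]benzoate
Conditions: IBX (2.2 equiv), DMSO, 70 °C
Reagents that add atoms: none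
Why: IBX dehydrogenation through the more substituted enol (C5=C6) should give the 6-methyl-6-en-5-one, since only C6–C7 can be desaturated (C4 abuts the quaternary C3a); this also removes the undefined C6 centre.

**Step 16**
Reactants: 24 silyl-protected target
Product: 25 (1R,3R,3aS,8R,8aR)-3-(acetyloxy)-1-hydroxy-3a,6-dimethyl-5-oxo-1-(propan-2-yl)-1,2,3,3a,4,5,8,8a-octahydroazulen-8-yl 4-hydroxybenzoate (target)
Conditions: HF·pyridine, THF, 0 °C to rt
Reagents that add atoms: none
Why: Fluoride cleavage of the aryl silyl ether should free the phenol under buffered conditions that spare both esters, the tertiary alcohol and the γ-acyloxy enone.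

**Compound list**
1 | (S)-terpinen-4-ol | CC1=CC[C@](O)(C(C)C)CC1 | starting material
2 | (1R,3R)-4-methyl-1-(propan-2-yl)cyclohex-4-ene-1,3-diol | O[C@@H]1C[C@@](O)(C(C)C)CC=C1C | intermediate
3 | (1R,3R)-4-methyl-1-(propan-2-yl)-1,3-bis(triethylsilyloxy)cyclohex-4-ene | CC[Si](CC)(CC)O[C@@H]1C[C@@](O[Si](CC)(CC)CC)(C(C)C)CC=C1C | intermediate
4 | secondary ozonide (1,2,4-trioxolane) of 3 | CC[Si](CC)(CC)O[C@@H]1C[C@@](O[Si](CC)(CC)CC)(C(C)C)CC2OOC1(C)O2 | intermediate
5 | (3S,5R)-6-oxo-3-(propan-2-yl)-3,5-bis(triethylsilyloxy)heptanal | CC[Si](CC)(CC)O[C@@H](C(C)=O)C[C@@](O[Si](CC)(CC)CC)(C(C)C)CC=O | intermediate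
6 | (3R,5R)-2-methyl-5-(propan-2-yl)-3,5-bis(triethylsilyloxy)cyclopent-1-ene-1-carbaldehyde | CC[Si](CC)(CC)O[C@@H]1C[C@@](O[Si](CC)(CC)CC)(C(C)C)C(C=O)=C1C | intermediate
7 | (4-bromobut-1-yn-1-yl)trimethylsilane | C[Si](C)(C)C#CCCBr | starting material
8 | [4-(trimethylsilyl)but-3-yn-1-yl]magnesium bromide | C[Si](C)(C)C#CCC[Mg]Br | intermediate
9 | bromomagnesium alkoxide of the silylalkyne adduct of 6 | CC[Si](CC)(CC)O[C@@H]1C[C@@](O[Si](CC)(CC)CC)(C(C)C)C(C(O[Mg]Br)CCC#C[Si](C)(C)C)=C1C | intermediate
10 | 1-[(3R,5R)-2-methyl-5-(propan-2-yl)-3,5-bis(triethylsilyloxy)cyclopent-1-en-1-yl]pent-4-yn-1-ol (carbinol epimers) | CC[Si](CC)(CC)O[C@@H]1C[C@@](O[Si](CC)(CC)CC)(C(C)C)C(C(O)CCC#C)=C1C | intermediate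
11 | 1-[(3R,5R)-2-methyl-5-(propan-2-yl)-3,5-bis(triethylsilyloxy)cyclopent-1-en-1-yl]pent-4-yn-1-one | CC[Si](CC)(CC)O[C@@H]1C[C@@](O[Si](CC)(CC)CC)(C(C)C)C(C(=O)CCC#C)=C1C | intermediate
12 | (1R)-1-[(3R,5R)-2-methyl-5-(propan-2-yl)-3,5-bis(triethylsilyloxy)cyclopent-1-en-1-yl]pent-4-yn-1-ol | CC[Si](CC)(CC)O[C@@H]1C[C@@](O[Si](CC)(CC)CC)(C(C)C)C([C@H](O)CCC#C)=C1C | intermediate
13 | (2R)-2-[(3R,5R)-2-methyl-5-(propan-2-yl)-3,5-bis(triethylsilyloxy)cyclopent-1-en-1-yl]-5-methylideneoxolane | CC[Si](CC)(CC)O[C@@H]1C[C@@](O[Si](CC)(CC)CC)(C(C)C)C([C@H]2CCC(=C)O2)=C1C | intermediate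
14 | (1R,3R,3aS)-3a-methyl-1-(propan-2-yl)-1,3-bis(triethylsilyloxy)-2,3,3a,4,6,7-hexahydroazulen-5(1H)-one | CC[Si](CC)(CC)O[C@@H]1C[C@@](O[Si](CC)(CC)CC)(C(C)C)C2=CCCC(=O)C[C@]12C | intermediate
15 | lithium C5=C6 enolate of 14 | CC[Si](CC)(CC)O[C@@H]1C[C@@](O[Si](CC)(CC)CC)(C(C)C)C2=CCC=C(O[Li])C[C@]12C | intermediate
16 | (1R,3R,3aS)-3a,6-dimethyl-1-(propan-2-yl)-1,3-bis(triethylsilyloxy)-2,3,3a,4,6,7-hexahydroazulen-5(1H)-one (C6 epimers) | CC[Si](CC)(CC)O[C@@H]1C[C@@](O[Si](CC)(CC)CC)(C(C)C)C2=CCC(C)C(=O)C[C@]12C | intermediate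
17 | ethylene ketal of 16 (C6 epimers) | CC[Si](CC)(CC)O[C@@H]1C[C@@](O[Si](CC)(CC)CC)(C(C)C)C2=CCC(C)C3(OCCO3)C[C@]12C | intermediate
18 | C8 alkylborane from 17 (8a-H and 8-B on the same face) | CC[Si](CC)(CC)O[C@@H]1C[C@@](O[Si](CC)(CC)CC)(C(C)C)[C@H]2[C@H](B)CC(C)C3(OCCO3)C[C@]12C | intermediate
19 | (1R,3R,3aS,8R,8aR)-3a,6-dimethyl-1-(propan-2-yl)-1,3-bis(triethylsilyloxy)octahydro-1H-spiro[azulene-5,2'-[1,3]dioxolan]-8-ol (C6 epimers) | CC[Si](CC)(CC)O[C@@H]1C[C@@](O[Si](CC)(CC)CC)(C(C)C)[C@H]2[C@H](O)CC(C)C3(OCCO3)C[C@]12C | intermediate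
20 | 4-[(tert-butyldimethylsilyl)oxy]benzoic acid | CC(C)(C)[Si](C)(C)Oc1ccc(cc1)C(=O)O | starting material
21 | 8-O-[4-(tert-butyldimethylsilyloxy)benzoyl] ester of 19 (C6 epimers) | CC[Si](CC)(CC)O[C@@H]1C[C@@](O[Si](CC)(CC)CC)(C(C)C)[C@H]2[C@H](OC(=O)c3ccc(O[Si](C)(C)C(C)(C)C)cc3)CC(C)C4(OCCO4)C[C@]12C | intermediate
22 | (1R,3R,3aS,8R,8aR)-1,3-dihydroxy-3a,6-dimethyl-5-oxo-1-(propan-2-yl)decahydroazulen-8-yl 4-[(tert-butyldimethylsilyl)oxy]benzoate (C6 epimers) | O[C@@H]1C[C@@](O)(C(C)C)[C@H]2[C@H](OC(=O)c3ccc(O[Si](C)(C)C(C)(C)C)cc3)CC(C)C(=O)C[C@]12C | intermediate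
23 | (1R,3R,3aS,8R,8aR)-3-(acetyloxy)-1-hydroxy-3a,6-dimethyl-5-oxo-1-(propan-2-yl)decahydroazulen-8-yl 4-[(tert-butyldimethylsilyl)oxy]benzoate (C6 epimers) | CC(=O)O[C@@H]1C[C@@](O)(C(C)C)[C@H]2[C@H](OC(=O)c3ccc(O[Si](C)(C)C(C)(C)C)cc3)CC(C)C(=O)C[C@]12C | intermediate
24 | (1R,3R,3aS,8R,8aR)-3-(acetyloxy)-1-hydroxy-3a,6-dimethyl-5-oxo-1-(propan-2-yl)-1,2,3,3a,4,5,8,8a-octahydroazulen-8-yl 4-[(tert-butyldimethylsilyl)oxy]benzoate | CC(=O)O[C@@H]1C[C@@](O)(C(C)C)[C@H]2[C@H](OC(=O)c3ccc(O[Si](C)(C)C(C)(C)C)cc3)C=C(C)C(=O)C[C@]12C | intermediate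
25 | (1R,3R,3aS,8R,8aR)-3-(acetyloxy)-1-hydroxy-3a,6-dimethyl-5-oxo-1-(propan-2-yl)-1,2,3,3a,4,5,8,8a-octahydroazulen-8-yl 4-hydroxybenzoate | CC(=O)O[C@@H]1C[C@@](O)(C(C)C)[C@H]2[C@H](OC(=O)c3ccc(O)cc3)C=C(C)C(=O)C[C@]12C | target

**Step count and risks**
Total step count: 16. Longest linear sequence: 16 steps (from 1; 7 and 20 are purchased).

Steps most likely to fail:

1. Step 8. Under the basic conditions the terminal alkyne may isomerise to the allene, or 13 may isomerise to the endocyclic enol ether, faster than the rearrangement at the temperature that the fully substituted terminus demands. The fallback sets out from 12 and avoids oxyanion chemistry. Cationic monovalent gold (Ph3PAuCl/AgOTf, 2 mol %) in MeOH/CH2Cl2 at rt should give, by 5-exo-dig alkoxyauration and capture of methanol, the cyclic methyl ketal F1. Treatment with TMSOTf and iPr2NEt in CH2Cl2 at −20 °C should eliminate methanol toward the methyl group and give 13 as an isolated compound. Heating 13 in xylene at 140 °C over K2CO3 should then effect the neutral Claisen shift, and the route is rejoined at 14.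

2. Step 11. Borane may add with poor facial selectivity (attack from the face of the isopropyl and angular methyl groups would give the cis-fused C8/C8a diastereomer) or too slowly at an alkene flanked by two quaternary carbons. The fallback sets out from 17 and delivers hydrogen from the C1 oxygen. Bu4NF in THF should give the diol F2, and Ac2O/pyridine should acetylate only the secondary C3 hydroxyl to give the monoacetate F3. (HMe2Si)2NH should convert the tertiary allylic hydroxyl into the dimethylsilyl ether F4. The zerovalent platinum catalyst Pt2[(CH2=CHSiMe2)2O]3 should then bring about intramolecular 5-endo hydrosilylation to the oxasilolane F5, with H on C8a and Si on C8, both on the face of O1. Tamao–Fleming oxidation (KF, KHCO3, H2O2, THF/MeOH) should give the diol F6 with retention at C8. Steglich esterification with 20 should give the ester ketal F7, and 1 M HCl/THF removes the ketal, so the route is rejoined at 23.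

3. Step 1. Oxygen may be delivered to the wrong face, or the allylic alcohol may be over-oxidised to the enone, lowering the cis-diol. The fallback sets out from 1. The crude SeO2/t-BuOOH mixture is oxidised fully with MnO2 in CH2Cl2 to the enone F8. Narasaka–Prasad reduction (Et2BOMe, NaBH4, THF/MeOH, −78 °C) should follow, in which the boron chelate bridging the axial tertiary alkoxide and the carbonyl blocks one face, so hydride arrives from the other and gives the cis-diol; the route is rejoined at 2.

**Further compounds**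
F1 | step 8 | (2R)-2-[(3R,5R)-2-methyl-5-(propan-2-yl)-3,5-bis(triethylsilyloxy)cyclopent-1-en-1-yl]-5-methoxy-5-methyloxolane (ketal epimers) | CC[Si](CC)(CC)O[C@@H]1C[C@@](O[Si](CC)(CC)CC)(C(C)C)C([C@H]2CCC(C)(OC)O2)=C1C
F2 | step 11 | 1,3-diol from 17 (ketal retained, C6 epimers) | O[C@@H]1C[C@@](O)(C(C)C)C2=CCC(C)C3(OCCO3)C[C@]12C
F3 | step 11 | C3 monoacetate of F2 | CC(=O)O[C@@H]1C[C@@](O)(C(C)C)C2=CCC(C)C3(OCCO3)C[C@]12C
F4 | step 11 | C1 dimethylsilyl ether of F3 | CC(=O)O[C@@H]1C[C@@](O[SiH](C)C)(C(C)C)C2=CCC(C)C3(OCCO3)C[C@]12C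
F5 | step 11 | oxasilolane bridging O1 and C8 (8a-H and 8-Si on the face of O1) | CC(=O)O[C@@H]1C[C@@](O[Si]4(C)C)(C(C)C)[C@H]2[C@H]4CC(C)C3(OCCO3)C[C@]12C
F6 | step 11 | C3 acetate 1,8-diol ketal | CC(=O)O[C@@H]1C[C@@](O)(C(C)C)[C@H]2[C@H](O)CC(C)C3(OCCO3)C[C@]12C
F7 | step 11 | 8-O-[4-(tert-butyldimethylsilyloxy)benzoyl] ester of F6 | CC(=O)O[C@@H]1C[C@@](O)(C(C)C)[C@H]2[C@H](OC(=O)c3ccc(O[Si](C)(C)C(C)(C)C)cc3)CC(C)C4(OCCO4)C[C@]12C
F8 | step 1 | (5R)-5-hydroxy-2-methyl-5-(propan-2-yl)cyclohex-2-en-1-one | O=C1C[C@@](O)(C(C)C)CC=C1C
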